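**Retrosynthetic overview**
- The central sp2–sp2 single bond of the (E,E)-diene is cut last: an oxidative boron-Heck coupling joins the (E)-alkenyl pinacol boronate of the ring C10 fragment to unprotected (S)-linalool. The boronate comes from C–H borylation of an isopropenyl cis-bromohydrin.
- The bromohydrin comes from methyl addition to cis-2-bromo-4-isopropenylcyclohexanone, that from bromination of a regiodefined enol derivative, and that from nopinone and (−)-β-pinene.
- Feature on which the strategy rests: the cyclohexane carries, in a row, C(CH3)(OH), CHBr, CH2 and CH(side chain), with OH, Br and side chain all cis, so anti opening of a limonene epoxide cannot give it. These four atoms are C2 (carbonyl), C1 (bridgehead), C7 (bridge) and C5 (bridgehead) of nopinone, and the gem-dimethyl carbon C6 becomes the methyl-bearing diene carbon. Because 4-isopropenylcyclohexanone is achiral, the chirality must be carried by an enol double bond fixed toward C1, which cleavage of the C1–C6 cyclobutane bond provides.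
- No ring is closed. The six-membered ring is uncovered by opening the four-membered ring of the bicyclo[3.1.1]heptane, then brominated and methylated, and the linalool chain is attached last.

Key step: step 2

Remark on the chemistry: under zinc-acetate-buffered acylative conditions the C6 cation is taken to be captured as its tertiary acetate faster than it loses a proton, so the isopropenyl group is released in a separate thermal syn-elimination (step 3).

Step 1
Reactants: 1 (1S,5S)-(−)-β-pinene
Product: 2 (1R,5S)-(+)-nopinone (6,6-dimethylbicyclo[3.1.1]heptan-2-one)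
Conditions: O3, CH2Cl2/MeOH, −78 °C; then Me2S, −78 °C → rt
Reagents that add atoms: ozone, O=[O+][O-]
Why: Ozonolysis with reductive work-up cleaves only the exocyclic methylene and leaves both bridgehead stereocentres untouched.

Step 2
Reactants: 2 (1R,5S)-(+)-nopinone
Product: 3 (S)-4-(2-acetoxypropan-2-yl)cyclohex-1-en-1-yl acetate
Conditions: Ac2O, BF3·OEt2, Zn(OAc)2, 0 °C → rt
Reagents that add atoms: acetic anhydride, CC(=O)OC(C)=O
Why: Acetylation of the BF3-activated carbonyl oxygen gives an acyloxy-stabilised cation at C2 whose empty orbital is aligned with the strained C1–C6 bond; heterolysis of that bond releases the cyclobutane strain, leaves the enol acetate double bond between C2 and the former bridgehead C1, and places the charge on tertiary C6, where acetate from the Zn(OAc)2 buffer adds. The closest known reaction type is the Lewis-acid/anhydride fission of nopinone-type cyclobutyl ketones to optically active 4-substituted cyclohexenyl acetates. No bond to the skeleton is formed and no ring closes: the bicyclo[3.1.1]heptane opens to a single cyclohexene. No new stereocentre arises; C5 is untouched and, since C1 has become sp2, now owes its chirality solely to the position of the enol double bond. The step needs cleavage of C1–C6 rather than C1–C7, and no proton loss or hydride shift at C5–H: the first is secured because only C6 can carry a tertiary cation, the second because buffered acetate traps that cation before the neighbouring methine hydrogen can move.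

Step 3
Reactants: 3 (S)-4-(2-acetoxypropan-2-yl)cyclohex-1-en-1-yl acetate
Product: 4 (S)-4-(prop-1-en-2-yl)cyclohex-1-en-1-yl acetate
Conditions: flash vacuum pyrolysis, quartz tube, about 430 °C, 0.1 mbar; chromatography on AgNO3-impregnated SiO2
Reagents that add atoms: none
Why: Ester pyrolysis (thermal syn-elimination through a six-membered cyclic transition state) needs no acid, base or cation, so the enol acetate and its double-bond position should survive; six methyl hydrogens against one ring methine hydrogen bias the elimination toward isopropenyl, and the achiral isopropylidene isomer from the minor path is removed on the silver-loaded silica and cannot erode the enantiopurity.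

Step 4
Reactants: 4 (S)-4-(prop-1-en-2-yl)cyclohex-1-en-1-yl acetate
Product: 6 (S)-trimethyl{[4-(prop-1-en-2-yl)cyclohex-1-en-1-yl]oxy}silane, via lithium enolate 5 (not isolated)
Conditions: MeLi (2.1 equiv), THF, 0 °C (4 added to MeLi); then TMSCl (2.5 equiv), Et3N, −78 °C → rt
Reagents that add atoms: chlorotrimethylsilane, C[Si](C)(C)Cl
Why: Cleavage of an enol acetate with two equivalents of methyllithium gives the lithium enolate with the double bond where the acetate had it, provided no free ketone is ever present, and O-silylation freezes this regiochemistry, which here equals the absolute configuration because the other enol regioisomer is the enantiomer.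

Step 5
Reactants: 6 (S)-trimethyl{[4-(prop-1-en-2-yl)cyclohex-1-en-1-yl]oxy}silane
Product: 7 (2R,4S)-2-bromo-4-(prop-1-en-2-yl)cyclohexan-1-one (trans, bromine axial)
Conditions: NBS, NaHCO3, THF, −78 → 0 °C
Reagents that add atoms: N-bromosuccinimide, O=C1CCC(=O)N1Br
Why: Electrophilic bromination of a silyl enol ether with NBS is specific for the enol carbon (the former bridgehead C1) and far faster than attack on the isopropenyl group, the buffered medium forms no HBr so bromine cannot move to the other alpha carbon through an enol, and axial attack on the half-chair with equatorial isopropenyl should give mainly the axial bromide, trans to isopropenyl, with some cis isomer 8; the mixture is carried on.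

Step 6
Reactants: 7 (2R,4S)-2-bromo-4-(prop-1-en-2-yl)cyclohexan-1-one
Product: 8 (2S,4S)-2-bromo-4-(prop-1-en-2-yl)cyclohexan-1-one (cis, bromine equatorial)
Conditions: LiBr (1 equiv), MeCN, rt; chromatography, recovered 7 equilibrated again
Reagents that add atoms: lithium bromide, [Li+].[Br-]
Why: Finkelstein-type degenerate SN2 exchange by bromide at the activated alpha-keto carbon inverts C2 repeatedly without enolisation, so the kinetic axial bromide equilibrates with the diequatorial cis isomer, which the polar solvent is expected to favour only moderately; the isomers are separated and the trans isomer is recycled.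

Step 7
Reactants: 8 (2S,4S)-2-bromo-4-(prop-1-en-2-yl)cyclohexan-1-one and 9 methylmagnesium bromide
Product: 10 (1R,2S,4S)-2-bromo-1-methyl-4-(prop-1-en-2-yl)cyclohexan-1-ol
Conditions: MeMgBr, CeCl3 (anhydrous), THF, −78 °C; aq NH4Cl added at −78 °C
Reagents that add atoms: methylmagnesium bromide (9), C[Mg]Br
Why: 1,2-Addition of the non-basic organocerium reagent avoids enolisation and halogen–metal exchange, and methyl enters trans to bromine, either by equatorial attack on the chair with equatorial bromine or by dipole-controlled attack anti to the axial C–Br bond of the flipped chair, both leading to the same product; the new carbinol centre therefore has equatorial methyl and axial hydroxyl cis to bromine and to isopropenyl, as in the classical Grignard additions to 2-halocyclohexanones that give cis-halohydrins, and the cold quench prevents semipinacol ring contraction of the halohydrin alkoxide.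

Step 8
Reactants: 10 (1R,2S,4S)-2-bromo-1-methyl-4-(prop-1-en-2-yl)cyclohexan-1-ol
Product: 11 {[(1R,2S,4S)-2-bromo-1-methyl-4-(prop-1-en-2-yl)cyclohexyl]oxy}trimethylsilane
Conditions: TMSOTf, 2,6-lutidine, CH2Cl2, −78 → 0 °C
Reagents that add atoms: trimethylsilyl trifluoromethanesulfonate, C[Si](C)(C)OS(=O)(=O)C(F)(F)F
Why: Silylation of the hindered tertiary alcohol with a silyl triflate and a hindered base masks the O–H, which could otherwise consume boron reagent by O-borylation in the next step; no stereocentre is affected.

Step 9
Reactants: 11 {[(1R,2S,4S)-2-bromo-1-methyl-4-(prop-1-en-2-yl)cyclohexyl]oxy}trimethylsilane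
Product: 13 (1R,2S,4S)-2-bromo-1-methyl-4-[(E)-1-(4,4,5,5-tetramethyl-1,3,2-dioxaborolan-2-yl)prop-1-en-2-yl]cyclohexan-1-ol, via silyl ether boronate 12 (not isolated)
Conditions: B2pin2, trans-RhCl(CO)(PPh3)2 (5 mol %), toluene/MeCN 3:1, 80 °C; then aq citric acid, MeOH, rt
Reagents that add atoms: bis(pinacolato)diboron, CC1(C)OB(OC1(C)C)B1OC(C)(C)C(C)(C)O1
Why: Rhodium-catalysed dehydrogenative borylation of a 1,1-disubstituted alkene: the rhodium boryl adds across the isopropenyl group with boron on the terminal carbon, and beta-hydride elimination from the CH2B carbon restores the alkene in conjugation with boron, the boryl group ending anti to the bulky ring (E); the secondary bromide next to a quaternary carbon should resist oxidative addition, and the silyl ether is removed by the mild acidic work-up without harming the boronate.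

Step 10
Reactants: 13 (1R,2S,4S)-2-bromo-1-methyl-4-[(E)-1-(4,4,5,5-tetramethyl-1,3,2-dioxaborolan-2-yl)prop-1-en-2-yl]cyclohexan-1-ol and 14 (S)-(+)-linalool (3 equiv)
Product: 15 (1R,2S,4S)-2-bromo-4-[(2E,4E,6S)-6-hydroxy-6,10-dimethylundeca-2,4,9-trien-2-yl]-1-methylcyclohexan-1-ol (target)
Conditions: Pd(OAc)2 (10 mol %), 2,9-dimethyl-1,10-phenanthroline, O2 (1 atm), DMA, 23–45 °C
Reagents that add atoms: none
Why: Oxidative boron-Heck reaction under base-free conditions with O2 as terminal oxidant: transmetalation of the alkenyl boronate to divalent palladium keeps the E geometry, syn carbopalladation places the alkenyl group on the terminal vinyl carbon of linalool, and syn beta-hydride elimination, possible only toward the new CH2 because the carbinol carbon has no hydrogen, gives the E disubstituted alkene; the free tertiary alcohols, the trisubstituted alkene and the alkyl bromide should not react, and both carbinol stereocentres are untouched.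

**Compound list**
1 | (1S,5S)-(−)-β-pinene | C=C1CC[C@H]2C[C@@H]1C2(C)C | starting material
2 | (1R,5S)-(+)-nopinone | O=C1CC[C@H]2C[C@@H]1C2(C)C | intermediate
3 | (S)-4-(2-acetoxypropan-2-yl)cyclohex-1-en-1-yl acetate | CC(=O)OC(C)(C)[C@H]1CCC(OC(C)=O)=CC1 | intermediate
4 | (S)-4-(prop-1-en-2-yl)cyclohex-1-en-1-yl acetate | C=C(C)[C@H]1CCC(OC(C)=O)=CC1 | intermediate
5 | lithium (S)-4-(prop-1-en-2-yl)cyclohex-1-en-1-olate | C=C(C)[C@H]1CCC(O[Li])=CC1 | intermediate
6 | (S)-trimethyl{[4-(prop-1-en-2-yl)cyclohex-1-en-1-yl]oxy}silane | C=C(C)[C@H]1CCC(O[Si](C)(C)C)=CC1 | intermediate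
7 | (2R,4S)-2-bromo-4-(prop-1-en-2-yl)cyclohexan-1-one (trans) | C=C(C)[C@H]1CCC(=O)[C@H](Br)C1 | intermediate
8 | (2S,4S)-2-bromo-4-(prop-1-en-2-yl)cyclohexan-1-one (cis) | C=C(C)[C@H]1CCC(=O)[C@@H](Br)C1 | intermediate
9 | methylmagnesium bromide | C[Mg]Br | starting material
10 | (1R,2S,4S)-2-bromo-1-methyl-4-(prop-1-en-2-yl)cyclohexan-1-ol | C=C(C)[C@H]1CC[C@@](C)(O)[C@@H](Br)C1 | intermediate
11 | {[(1R,2S,4S)-2-bromo-1-methyl-4-(prop-1-en-2-yl)cyclohexyl]oxy}trimethylsilane | C=C(C)[C@H]1CC[C@@](C)(O[Si](C)(C)C)[C@@H](Br)C1 | intermediate
12 | trimethylsilyl ether of the (E)-alkenyl pinacol boronate 13 | CC1(C)OB(/C=C(\C)[C@H]2CC[C@@](C)(O[Si](C)(C)C)[C@@H](Br)C2)OC1(C)C | intermediate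
13 | (1R,2S,4S)-2-bromo-1-methyl-4-[(E)-1-(4,4,5,5-tetramethyl-1,3,2-dioxaborolan-2-yl)prop-1-en-2-yl]cyclohexan-1-ol | CC1(C)OB(/C=C(\C)[C@H]2CC[C@@](C)(O)[C@@H](Br)C2)OC1(C)C | intermediate
14 | (S)-(+)-linalool | CC(C)=CCC[C@](C)(O)C=C | starting material
15 | (1R,2S,4S)-2-bromo-4-[(2E,4E,6S)-6-hydroxy-6,10-dimethylundeca-2,4,9-trien-2-yl]-1-methylcyclohexan-1-ol | CC(C)=CCC[C@](C)(O)/C=C/C=C(\C)[C@H]1CC[C@@](C)(O)[C@@H](Br)C1 | target

**Step count**
Total steps: 10. Longest linear sequence: 10 steps (1 to 15); 9 and 14 are bought.

**Steps most likely to fail**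

Step 9. The rhodium alkyl formed after boryl insertion may eliminate hydride toward the methyl group or the ring methine instead of the CH2B carbon, giving allyl boronates, poor E/Z control or loss of the ring stereocentre. Fallback, setting out from 11 and returning at 12: ozonolysis of the isopropenyl group (O3, CH2Cl2, −78 °C; Me2S) should give the methyl ketone 1-[(1S,3S,4R)-3-bromo-4-methyl-4-(trimethylsilyloxy)cyclohexyl]ethan-1-one F6. A boron–Wittig olefination of F6 with bis(pinacolboryl)methane deprotonated by lithium 2,2,6,6-tetramethylpiperidide (THF, −78 °C → rt) should then give the trisubstituted alkenyl boronate 12 with boron trans to the ring. 12 is desilylated to 13 as in step 9.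

Step 10. Oxidative homocoupling or protodeboronation of the hindered trisubstituted alkenyl boronate may outrun insertion into the unactivated vinyl group, or insertion may lose regiocontrol. Fallback, setting out from 13 and returning at 15: iododeboronation with N-iodosuccinimide in MeCN, with retention, should give (1R,2S,4S)-2-bromo-4-[(E)-1-iodoprop-1-en-2-yl]-1-methylcyclohexan-1-ol F7. A classical Mizoroki–Heck reaction of F7 with 14 under phosphine-free conditions with a silver base (Pd(OAc)2, Ag2CO3, DMF, rt; zerovalent palladium cycle) should then give 15; the tertiary allylic alcohol again allows beta-hydride elimination only toward the diene.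

Step 3. The hot tube may abstract the ring methine hydrogen competitively, or degrade the enol ester by thermal acyl migration or ketene loss. Fallback, setting out from 3 and returning at 11: the tertiary acetate is kept as a masked isopropenyl group until the stereocentres are locked.
- Direct bromination of the enol acetate of 3 with NBS in aqueous THF/NaHCO3 (no competing alkene) should give the trans bromoketone 2-[(1S,3R)-3-bromo-4-oxocyclohexyl]propan-2-yl acetate F1.
- LiBr in MeCN equilibrates F1 to the cis bromoketone 2-[(1S,3S)-3-bromo-4-oxocyclohexyl]propan-2-yl acetate F2.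
- Ester-tolerant methyl transfer from MeTi(OiPr)3 gives the bromohydrin 2-[(1S,3S,4R)-3-bromo-4-hydroxy-4-methylcyclohexyl]propan-2-yl acetate F3.
- TMSOTf/2,6-lutidine gives the silyl ether 2-[(1S,3S,4R)-3-bromo-4-methyl-4-(trimethylsilyloxy)cyclohexyl]propan-2-yl acetate F4.
- i-Bu2AlH at −78 °C removes the acetate to give 2-[(1S,3S,4R)-3-bromo-4-methyl-4-(trimethylsilyloxy)cyclohexyl]propan-2-ol F5.
- Low-temperature dehydration with SOCl2/pyridine (E2 toward the accessible methyl hydrogens) should then give 11.

**Further compounds**
F1 | step 3 | 2-[(1S,3R)-3-bromo-4-oxocyclohexyl]propan-2-yl acetate | CC(=O)OC(C)(C)[C@H]1CCC(=O)[C@H](Br)C1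
F2 | step 3 | 2-[(1S,3S)-3-bromo-4-oxocyclohexyl]propan-2-yl acetate | CC(=O)OC(C)(C)[C@H]1CCC(=O)[C@@H](Br)C1
F3 | step 3 | 2-[(1S,3S,4R)-3-bromo-4-hydroxy-4-methylcyclohexyl]propan-2-yl acetate | CC(=O)OC(C)(C)[C@H]1CC[C@@](C)(O)[C@@H](Br)C1
F4 | step 3 | 2-[(1S,3S,4R)-3-bromo-4-methyl-4-(trimethylsilyloxy)cyclohexyl]propan-2-yl acetate | CC(=O)OC(C)(C)[C@H]1CC[C@@](C)(O[Si](C)(C)C)[C@@H](Br)C1
F5 | step 3 | 2-[(1S,3S,4R)-3-bromo-4-methyl-4-(trimethylsilyloxy)cyclohexyl]propan-2-ol | CC(C)(O)[C@H]1CC[C@@](C)(O[Si](C)(C)C)[C@@H](Br)C1
F6 | step 9 | 1-[(1S,3S,4R)-3-bromo-4-methyl-4-(trimethylsilyloxy)cyclohexyl]ethan-1-one | CC(=O)[C@H]1CC[C@@](C)(O[Si](C)(C)C)[C@@H](Br)C1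
F7 | step 10 | (1R,2S,4S)-2-bromo-4-[(E)-1-iodoprop-1-en-2-yl]-1-methylcyclohexan-1-ol | I/C=C(\C)[C@H]1CC[C@@](C)(O)[C@@H](Br)C1
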